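**Plan**

1. Cuts, in retrosynthetic order: O4–H to O4–CH3; the C1–acyl bond; the C7 prenyl group (back to C7=CH2, then C7=O, then C7–O); C2=O (back to CH2); then the key cut, C1–C8 together with a temporary C7–O–C9 oxa-bridge, which opens ring B (C1–C8–C7–C6–C5–C9); last, the two C–C bonds at C5.
2. Enabling feature: without its acyl group C1 is equivalent to C3, and C9 to C4, so ring A (C1–C2–C3–C4–C5–C9) has a mirror plane through C2 and C5. It maps onto a 6,6-dialkyl-1,5-dimethoxycyclohexa-1,4-diene with two equivalent enol ethers, and C6–C7–C8 with its methyl and homoprenyl groups is nerol (C7=C8 is its 2,3-alkene).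
3. Forward: ring A comes from an arene (Birch reduction, two alkylations at C5); ring B is closed last by an epoxide-opening cyclisation; C2 oxidation, C7 adjustment, C1 acylation and O-demethylation follow.
4. Stereochemistry: the only catalyst-set element is the (2R,3S)-oxirane of nerol (Sharpless). In the key step it sets C8 by inversion and, through a chair transition state, selects one enol ether, which fixes C1, C5 and C9.
5. C7 is set afterwards by substrate control (exo-face hydroboration of a 7-methylene compound puts the prenyl arm endo). The side-chain stereocentre is bought as (R)-2-methylbutanoic acid.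

Key step: step 6

Conventions: C1 = acyl bridgehead, C2–C4 = enolised β-diketone bridge, C5 = prenyl bridgehead, C6 = CH2, C7 = CH, C8 = quaternary carbon, C9 = bridging C=O. On ring B "endo" is the face of the C2–C4 bridge and "exo" the opposite face. In the target the C7 prenyl and C8 methyl are endo and the C8 homoprenyl is exo.

Assumption: the target is one enol tautomer of a freely equilibrating β-diketone, and enantiopure (R)-2-methylbutanoic acid is purchased.

**Route**

Step 1
Reactants: 1 nerol
Product: 2 (2R,3S)-2,3-epoxynerol
Conditions: Ti(OiPr)4 (cat.), D-(−)-diethyl tartrate (cat.), t-BuOOH, 4 Å MS, CH2Cl2, −20 °C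
Reagents that add atoms: tert-butyl hydroperoxide CC(C)(C)OO
Why: Sharpless asymmetric epoxidation of a Z-allylic alcohol, in which the titanium–D-tartrate catalyst delivers oxygen to one alkene face and so sets both oxirane stereocentres (2R,3S), the tertiary one being the future C8.

Step 2
Reactants: 2 (2R,3S)-2,3-epoxynerol
Product: 4 epoxyneryl bromide, via mesylate 3 (not isolated)
Conditions: MsCl, Et3N, CH2Cl2, −20 °C; then LiBr, acetone, 0 °C to rt
Reagents that add atoms: lithium bromide [Li+].[Br-]; methanesulfonyl chloride CS(=O)(=O)Cl (its atoms stay only in 3)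
Why: Sulfonylation and Finkelstein-type SN2 displacement at the primary carbon leave both oxirane stereocentres untouched (the CIP label of the CH carbon changes to S only because CH2Br outranks the ring carbon).

Step 3
Reactants: 5 1,3-dimethoxybenzene
Product: 6 1,5-dimethoxycyclohexa-1,4-diene
Conditions: Li, liquid NH3, THF, t-BuOH, −78 to −33 °C
Reagents that add atoms: none
Why: Birch reduction of a resorcinol diether protonates the positions between and opposite the two methoxy groups and gives the unconjugated bis(enol ether).

Step 4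
Reactants: 6 1,5-dimethoxycyclohexa-1,4-diene; 7 prenyl bromide
Product: 9 6-prenyl-1,5-dimethoxycyclohexa-1,4-diene, via pentadienyllithium 8 (not isolated)
Conditions: t-BuLi, THF, −78 °C; then 7, −78 to 0 °C
Reagents that add atoms: none
Why: The CH2 flanked by the two methoxy-bearing sp2 carbons is deprotonated to a pentadienyl anion that is alkylated at its central carbon by SN2 reaction with the allylic bromide.

Step 5
Reactants: 9 6-prenyl-1,5-dimethoxycyclohexa-1,4-diene; 4 epoxyneryl bromide
Product: 11 6-prenyl-6-(epoxynerylmethyl) diene, via tertiary pentadienyllithium 10 (not isolated)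
Conditions: t-BuLi, THF, −78 °C; then 4, −78 to −20 °C
Reagents that add atoms: none
Why: A second deprotonation–SN2 alkylation at the same carbon (primary C–Br next to the hindered trisubstituted oxirane) builds the quaternary future C5, which is not yet a stereocentre because the two ring arms are identical.

Step 6
Reactants: 11 6-prenyl-6-(epoxynerylmethyl) diene
Product: 13 7,9-oxa-bridged bicyclo[3.3.1]nonene methyl ketal (C7–O exo; C8 homoprenyl exo), via oxocarbenium triflate 12 (not isolated)
Conditions: TMSOTf (released again in the last stage), 2,6-lutidine, CH2Cl2, −78 °C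
Reagents that add atoms: trimethylsilyl trifluoromethanesulfonate C[Si](C)(C)OS(=O)(=O)C(F)(F)F (its atoms stay only in 12)
Why: TMSOTf silylates the oxirane oxygen, enol ether carbon C1 attacks the tertiary oxirane carbon C8 anti to the departing oxygen to give oxocarbenium ion 12, and the C7 silyloxy oxygen then adds to C9 with release of the silyl group to give the mixed ketal. The closest known reaction type is the Lewis-acid-promoted epoxide-opening cyclisation of enol ethers (a Prins-type cation–olefin cyclisation terminated by oxygen), which is established for building bicyclo[3.3.1]nonanes from 6,6-disubstituted 1,5-dimethoxycyclohexa-1,4-dienes. Ring B closes through a chair in the 6-endo-tet mode with respect to the oxirane (both oxirane carbons inside the ring, enol-endo for the nucleophile), and the oxa-bridge closes 5-exo-trig onto the oxocarbenium carbon after ring B has flipped to the boat. C8 is set by stereospecific inversion, so the Z geometry of nerol places the homoprenyl chain exo (axial) and the methyl group endo; C1 and C5 are set by the choice between the two diastereotopic enol ethers, which is made by the chair transition state in which the C7–O bond is anti to the forming C1–C8 bond; C9 follows from the bridge and C7 keeps its configuration with oxygen exo. The step needs group selectivity (chair over boat closure), regioselectivity for the tertiary over the secondary oxirane carbon (better cation stabilisation, six- instead of five-membered ring) and chemoselectivity for the enol ether over the three trisubstituted alkenes (far higher π-nucleophilicity), while 2,6-lutidine buffers triflic acid so that the second enol ether survives.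

Step 7
Reactants: 13 oxa-bridged ketal
Product: 15 oxa-bridged vinylogous ester (C2 ketone), via allylic peroxide 14 (not isolated)
Conditions: t-BuOOH, PhI(OAc)2, Cs2CO3, EtOAc, −78 °C
Reagents that add atoms: tert-butyl hydroperoxide CC(C)(C)OO
Why: Radical allylic oxidation (tert-butylperoxyl hydrogen abstraction, peroxide formation, Kornblum–DeLaMare elimination) should take the C2–H bonds, which the adjacent enol ether makes weaker than the side-chain allylic C–H bonds, while the ketal masks C7–O and C9.

Step 8
Reactants: 15 oxa-bridged vinylogous ester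
Product: 16 7-exo-hydroxy-2,9-dione
Conditions: Me2BBr, CH2Cl2, −78 °C; then aq. NaHCO3
Reagents that add atoms: none
Why: Bromodialkylborane ketal cleavage opens the strained oxa-bridge to a methoxy-oxocarbenium ion that bromide demethylates to the C9 ketone, and at −78 °C the far less basic vinylogous ester should not be touched.

Step 9
Reactants: 16 7-exo-hydroxy-2,9-dione
Product: 17 2,7,9-trione
Conditions: Dess–Martin periodinane, CH2Cl2, 0 °C to rt
Reagents that add atoms: none
Why: Dess–Martin oxidation of the secondary alcohol removes the C7 stereocentre under neutral conditions that spare the alkenes and the vinylogous ester.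

Step 10
Reactants: 17 2,7,9-trione
Product: 18 7-methylidene-2,9-dione
Conditions: Ph3PCH3Br, KOtBu, THF, 0 °C to rt
Reagents that add atoms: methylenetriphenylphosphorane C=P(c1ccccc1)(c1ccccc1)c1ccccc1 (made in the flask from methyltriphenylphosphonium bromide)
Why: Wittig methylenation should select the C7 ketone, which has one CH2 neighbour, over the C9 ketone between two fully substituted carbons and over the ester-like C2 carbonyl.

Step 11
Reactants: 18 7-methylidene-2,9-dione; 19 1-bromo-2-methylprop-1-ene
Product: 21 7-endo-prenyl-2,9-dione, via alkylborane 20 (not isolated)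
Conditions: 9-BBN, THF, 0 °C to rt; then 19, Pd(dppf)Cl2 (cat.), AsPh3 (cat.), Cs2CO3, DMF/H2O, rt
Reagents that add atoms: 9-borabicyclo[3.3.1]nonane B1C2CCCC1CCC2 (its atoms stay only in 20)
Why: 9-BBN hydroboration discriminates the 1,1-disubstituted C7 methylene from the three trisubstituted alkenes and the hindered C9 ketone and should deliver hydrogen to C7 from the exo face (the endo face is shielded by the C2–C4 bridge, and sp2 and radical C7 centres of this ring system are attacked exo), so the CH2–boron arm ends endo and sets C7, and the B-alkyl Suzuki–Miyaura coupling with 19 then completes the prenyl group without touching that stereocentre.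

Step 12
Reactants: 21 7-endo-prenyl-2,9-dione
Product: 23 3-trimethylsilyl derivative, via vinyllithium 22 (not isolated)
Conditions: LDA (1.1 equiv), THF, −78 °C; then TMSCl
Reagents that add atoms: chlorotrimethylsilane C[Si](C)(C)Cl
Why: Directed α-lithiation of the β-methoxy enone at C3, its kinetically most acidic site, and C-silylation block C3 so that the next base can only reach the bridgehead.

Step 13
Reactants: 24 (R)-2-methylbutanoic acid
Product: 25 (R)-2-methylbutanoyl chloride
Conditions: (COCl)2, DMF (cat.), CH2Cl2, 0 °C to rt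
Reagents that add atoms: oxalyl chloride ClC(=O)C(Cl)=O
Why: Acid chloride formation through the Vilsmeier-type chloroiminium species runs without base, so no ketene forms and the α-stereocentre is retained.

Step 14
Reactants: 23 3-trimethylsilyl derivative; 25 (R)-2-methylbutanoyl chloride
Product: 27 1-acyl-3-trimethylsilyl vinylogous ester, via bridgehead lithium compound 26 (not isolated)
Conditions: LDA (2.5 equiv), THF, −78 °C; then 25 (excess), −78 °C; AcOH quench
Reagents that add atoms: none
Why: Bridgehead lithiation at C1 (flanked by the C2 and C9 carbonyls) gives a carbanion that cannot become a planar enolate and is therefore acylated on carbon (Claisen-type C-acylation), the C1 configuration being imposed by the bicycle and the acyl stereocentre arriving unchanged from 25 provided addition outruns ketene formation at −78 °C.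

Step 15
Reactants: 27 1-acyl-3-trimethylsilyl vinylogous ester
Product: 28 O-methyl ether of the target
Conditions: TBAF, AcOH, THF, 0 °C
Reagents that add atoms: none
Why: Fluoride-induced protodesilylation of the α-silyl enone removes the blocking group, and the acetic acid buffer suppresses retro-Claisen cleavage of the triketone.

Step 16
Reactants: 28 O-methyl ether of the target
Product: 29 target
Conditions: LiCl, DMSO, 120 °C; then dilute HCl work-up
Reagents that add atoms: none
Why: Krapcho-type SN2 demethylation of the vinylogous ester by chloride gives the β-diketone enolate under non-basic conditions, so the enolisable acyl stereocentre and the four ring stereocentres are not disturbed.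

**Compound list**

1 | nerol, (2Z)-3,7-dimethylocta-2,6-dien-1-ol | OC/C=C(/C)CCC=C(C)C | starting material
2 | [(2R,3S)-3-methyl-3-(4-methylpent-3-en-1-yl)oxiran-2-yl]methanol, (2R,3S)-2,3-epoxynerol | OC[C@H]1O[C@@]1(C)CCC=C(C)C | intermediate
3 | methanesulfonate of 2 | CS(=O)(=O)OC[C@H]1O[C@@]1(C)CCC=C(C)C | intermediate
4 | (2S,3S)-2-(bromomethyl)-3-methyl-3-(4-methylpent-3-en-1-yl)oxirane, epoxyneryl bromide (same spatial arrangement as 2) | BrC[C@H]1O[C@@]1(C)CCC=C(C)C | intermediate
5 | 1,3-dimethoxybenzene | COc1cccc(OC)c1 | starting material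
6 | 1,5-dimethoxycyclohexa-1,4-diene | COC1=CCC=C(OC)C1 | intermediate
7 | prenyl bromide, 1-bromo-3-methylbut-2-ene | CC(C)=CCBr | starting material
8 | 6-lithio-1,5-dimethoxycyclohexa-1,4-diene (delocalised pentadienyllithium) | COC1=CCC=C(OC)C1[Li] | intermediate
9 | 1,5-dimethoxy-6-(3-methylbut-2-en-1-yl)cyclohexa-1,4-diene | COC1=CCC=C(OC)C1CC=C(C)C | intermediate
10 | 6-lithio derivative of 9 | COC1=CCC=C(OC)C1([Li])CC=C(C)C | intermediate
11 | 1,5-dimethoxy-6-(3-methylbut-2-en-1-yl)-6-{[(2R,3S)-3-methyl-3-(4-methylpent-3-en-1-yl)oxiran-2-yl]methyl}cyclohexa-1,4-diene | COC1=CCC=C(OC)C1(CC=C(C)C)C[C@H]2O[C@@]2(C)CCC=C(C)C | intermediate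
12 | bicyclic C9 O-methyl oxocarbenium triflate with 7-exo trimethylsilyloxy group and 4-methoxy enol ether | COC1=CC[C@H]2[C@](C)(CCC=C(C)C)[C@H](O[Si](C)(C)C)C[C@]1(CC=C(C)C)C2=[O+]C.[O-]S(=O)(=O)C(F)(F)F | intermediate
13 | 4,9-dimethoxy-8-methyl-5-(3-methylbut-2-enyl)-8-(4-methylpent-3-enyl)-7,9-epoxybicyclo[3.3.1]non-3-ene; C7–O exo, C8 homoprenyl exo, C8 methyl endo | COC1=CC[C@H]2[C@](C)(CCC=C(C)C)[C@H]3C[C@]1(CC=C(C)C)[C@]2(OC)O3 | intermediate
14 | 2-(tert-butylperoxy) derivative of 13 (C2 epimers) | COC1=CC(OOC(C)(C)C)[C@H]2[C@](C)(CCC=C(C)C)[C@H]3C[C@]1(CC=C(C)C)[C@]2(OC)O3 | intermediate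
15 | 2-oxo derivative of 13 (vinylogous methyl ester, ketal intact) | COC1=CC(=O)[C@H]2[C@](C)(CCC=C(C)C)[C@H]3C[C@]1(CC=C(C)C)[C@]2(OC)O3 | intermediate
16 | 7-exo-hydroxy-4-methoxy-8-methyl-5-(3-methylbut-2-enyl)-8-(4-methylpent-3-enyl)bicyclo[3.3.1]non-3-ene-2,9-dione | COC1=CC(=O)[C@H]2[C@](C)(CCC=C(C)C)[C@H](O)C[C@]1(CC=C(C)C)C2=O | intermediate
17 | 4-methoxy-8-methyl-5-(3-methylbut-2-enyl)-8-(4-methylpent-3-enyl)bicyclo[3.3.1]non-3-ene-2,7,9-trione | COC1=CC(=O)[C@H]2[C@](C)(CCC=C(C)C)C(=O)C[C@]1(CC=C(C)C)C2=O | intermediate
18 | 7-methylidene analogue of 17 (2,9-dione) | COC1=CC(=O)[C@H]2[C@](C)(CCC=C(C)C)C(=C)C[C@]1(CC=C(C)C)C2=O | intermediate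
19 | 1-bromo-2-methylprop-1-ene | CC(C)=CBr | starting material
20 | 7-endo-[(9-borabicyclo[3.3.1]nonan-9-yl)methyl] compound, C7–H exo | COC1=CC(=O)[C@H]2[C@](C)(CCC=C(C)C)[C@@H](CB3C4CCCC3CCC4)C[C@]1(CC=C(C)C)C2=O | intermediate
21 | 4-methoxy-8-methyl-5,7-bis(3-methylbut-2-enyl)-8-(4-methylpent-3-enyl)bicyclo[3.3.1]non-3-ene-2,9-dione, 7-prenyl endo | COC1=CC(=O)[C@H]2[C@](C)(CCC=C(C)C)[C@@H](CC=C(C)C)C[C@]1(CC=C(C)C)C2=O | intermediate
22 | 3-lithio derivative of 21 | COC1=C([Li])C(=O)[C@H]2[C@](C)(CCC=C(C)C)[C@@H](CC=C(C)C)C[C@]1(CC=C(C)C)C2=O | intermediate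
23 | 3-trimethylsilyl derivative of 21 | COC1=C([Si](C)(C)C)C(=O)[C@H]2[C@](C)(CCC=C(C)C)[C@@H](CC=C(C)C)C[C@]1(CC=C(C)C)C2=O | intermediate
24 | (R)-2-methylbutanoic acid | CC[C@@H](C)C(=O)O | starting material
25 | (R)-2-methylbutanoyl chloride | CC[C@@H](C)C(=O)Cl | intermediate
26 | C1 bridgehead lithio derivative of 23 | COC1=C([Si](C)(C)C)C(=O)[C@@]2([Li])[C@](C)(CCC=C(C)C)[C@@H](CC=C(C)C)C[C@]1(CC=C(C)C)C2=O | intermediate
27 | 1-[(2R)-2-methylbutanoyl] derivative of 23 | COC1=C([Si](C)(C)C)C(=O)[C@@]2(C(=O)[C@H](C)CC)[C@](C)(CCC=C(C)C)[C@@H](CC=C(C)C)C[C@]1(CC=C(C)C)C2=O | intermediate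
28 | 4-O-methyl ether of the target | COC1=CC(=O)[C@@]2(C(=O)[C@H](C)CC)[C@](C)(CCC=C(C)C)[C@@H](CC=C(C)C)C[C@]1(CC=C(C)C)C2=O | intermediate
29 | (1S,5S,7S,8R)-4-hydroxy-8-methyl-1-[(2R)-2-methylbutanoyl]-5,7-bis(3-methylbut-2-en-1-yl)-8-(4-methylpent-3-en-1-yl)bicyclo[3.3.1]non-3-ene-2,9-dione | CC[C@@H](C)C(=O)[C@]12C(=O)C=C(O)[C@](CC=C(C)C)(C[C@H](CC=C(C)C)[C@@]1(C)CCC=C(C)C)C2=O | target

**Totals and risks**

Total step count: 16. Longest linear sequence: 13 steps (1, 2, 5–12, 14–16 from nerol; equally 3–12, 14–16 from 1,3-dimethoxybenzene).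

Steps most likely to fail:

Step 11. Hydrogen may be delivered to C7 with incomplete exo-face selectivity, because the exo C8 chain also crowds that face, and transmetalation of the congested endo alkylborane to palladium may be slower than protodeboronation. The fallback replaces the boron-to-palladium coupling by a nickel-catalysed reductive cross-electrophile coupling and inserts an isolable stage at which a minor C7 epimer can be removed. Borane 20, made from 18 as before, would be oxidised (NaBO3·4H2O, THF/H2O) to the endo primary alcohol F6. Iodination (I2, PPh3, imidazole, CH2Cl2) would give the primary iodide F7. Coupling of F7 with 19 (NiI2, 4,4'-di-tert-butyl-2,2'-bipyridine, Zn, DMA, rt) would return to the route at 21.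

Step 7. Peroxyl-radical hydrogen abstraction may not distinguish well enough between C2–H and the allylic C–H bonds of the prenyl and homoprenyl chains, and over-oxidation may follow. The fallback is a two-electron sequence that sets out from 13. Hydride abstraction at C2 by DDQ (wet CH2Cl2, 2,6-lutidine), which attacks only the electron-rich enol ether, and hydrolysis of the methoxyallyl cation would give the ring-A enone F1 (C2=C3–C4=O, ketal intact). Copper-catalysed conjugate borylation (B2pin2, CuCl, DPEphos, NaOtBu, MeOH, THF), to which isolated trisubstituted alkenes are inert, would give the β-boryl ketone F2. Oxidation in the same flask with NaBO3 would give the β-hydroxy ketone F3, and Dess–Martin oxidation (pyridine buffer) the 2,4-diketone F4. O-Methylation with TMSCHN2 (MeOH/CH2Cl2) would return to the route at 15, accompanied by the C2-methoxy regioisomer F5, which is removed by chromatography.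

Step 14. The acid chloride may be deprotonated to a ketene by the amide base or the bridgehead carbanion, which would erode the acyl stereocentre and lower conversion at the hindered bridgehead. The fallback replaces acylation by aldehyde addition and oxidation. Acid 24 would be reduced (LiAlH4, Et2O) to (R)-2-methylbutan-1-ol F8 and oxidised (TEMPO, PhI(OAc)2, CH2Cl2) to (R)-2-methylbutanal F9, used at once. Bridgehead lithium compound 26, generated from 23 as before, would add to F9 at −78 °C to give the carbinol F10 (both carbinol epimers serve). Dess–Martin oxidation would return to the route at 27.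

Further compounds
F1 | step 7 | ring-A enone (4-oxo-2-ene) with the 7,9-oxa-bridged methyl ketal intact | O=C1C=C[C@H]2[C@](C)(CCC=C(C)C)[C@H]3C[C@]1(CC=C(C)C)[C@]2(OC)O3
F2 | step 7 | 2-(pinacolboryl) 4-ketone (C2 epimers) | O=C1CC(B4OC(C)(C)C(C)(C)O4)[C@H]2[C@](C)(CCC=C(C)C)[C@H]3C[C@]1(CC=C(C)C)[C@]2(OC)O3
F3 | step 7 | 2-hydroxy 4-ketone (C2 epimers) | O=C1CC(O)[C@H]2[C@](C)(CCC=C(C)C)[C@H]3C[C@]1(CC=C(C)C)[C@]2(OC)O3
F4 | step 7 | 2,4-diketone with the oxa-bridged ketal | O=C1CC(=O)[C@H]2[C@](C)(CCC=C(C)C)[C@H]3C[C@]1(CC=C(C)C)[C@]2(OC)O3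
F5 | step 7 | regioisomer of 15 with methoxy on C2 and ketone at C4 | O=C1C=C(OC)[C@H]2[C@](C)(CCC=C(C)C)[C@H]3C[C@]1(CC=C(C)C)[C@]2(OC)O3
F6 | step 11 | 7-endo-hydroxymethyl compound | COC1=CC(=O)[C@H]2[C@](C)(CCC=C(C)C)[C@@H](CO)C[C@]1(CC=C(C)C)C2=O
F7 | step 11 | 7-endo-iodomethyl compound | COC1=CC(=O)[C@H]2[C@](C)(CCC=C(C)C)[C@@H](CI)C[C@]1(CC=C(C)C)C2=O
F8 | step 14 | (R)-2-methylbutan-1-ol | CC[C@@H](C)CO
F9 | step 14 | (R)-2-methylbutanal | CC[C@@H](C)C=O
F10 | step 14 | C1 (1-hydroxy-2-methylbutyl) adduct of 23 (carbinol epimers) | COC1=C([Si](C)(C)C)C(=O)[C@@]2(C(O)[C@H](C)CC)[C@](C)(CCC=C(C)C)[C@@H](CC=C(C)C)C[C@]1(CC=C(C)C)C2=O
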